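**Plan**

1. Ring numbering used below: in the target cyclohexene, C1 carries the aroyl group, C3=C4 is the alkene, C4 carries the 4-methylpent-3-enyl chain and C6 the phenyl group.
2. Retrosynthesis: (a) both MOM ethers come off last; (b) the C1–H/C2–H pair goes back to a C1=C2 alkene (dienone 26); (c) ring bonds C1–C2 and C4–C5 are cut together and the ketone carbon is joined to C5 by a temporary bond, giving 1-aryl-3-phenylcyclobutanol 15 and (Z)-β-iodo enal 23; (d) 15 is cut at the aryl–carbinol bond into 3-phenylcyclobutanone and an aryl iodide built from 5-methoxyresorcinol.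
3. Enabling feature: the ketone carbon, C1, C6 and C5 form a four-carbon chain with phenyl on its third carbon. Closed into a cyclobutanol, this chain is strained and has C6 on a mirror plane, so palladium-mediated cleavage of one of two enantiotopic ring bonds sets C6, makes C5 a carbon nucleophile and frees the ketone, whose only α-carbon (C1) then condenses with the cis formyl group.
4. Forward order: arene substituents (steps 1–4), temporary four-membered ring (step 5), side-chain iodo enal (steps 6–8), six-membered ring as a 1,3-diene in one operation (step 9), conjugate reduction (step 10), deprotection (step 11).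
5. Stereochemistry: C6 (R) from ligand-controlled desymmetrization in step 9; C1 (R) by equilibration to the trans ketone in step 10; the alkene position is fixed by the (Z)-iodo enal.

Key step: step 9

Assumption: the sense of induction of the chiral P,N ligand in the C–C cleavage cannot be predicted with certainty; the route is written for the ligand antipode that gives the required C6 configuration.

**Route**

Step 1
Reactants: 1 5-methoxyresorcinol; 2 chloromethyl methyl ether
Product: 3 1-methoxy-3,5-bis(methoxymethoxy)benzene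
Conditions: MOMCl (2.5 equiv), i-Pr2NEt (3 equiv), CH2Cl2, 0 °C to rt
Reagents that add atoms: chloromethyl methyl ether 2, COCCl
Why: Base-mediated O-alkylation of both phenols (Williamson-type MOM protection); the MOM ethers survive the organometallic steps and later act as ortho-directing groups.

Step 2
Reactants: 3 1-methoxy-3,5-bis(methoxymethoxy)benzene; 4 iodomethane
Product: 6 5-methoxy-1,3-bis(methoxymethoxy)-2-methylbenzene, via aryllithium 5 (not isolated)
Conditions: n-BuLi (1.1 equiv), THF, 0 °C; then MeI, −78 °C to rt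
Reagents that add atoms: iodomethane 4, CI
Why: Directed ortho-metalation, in which the ring C–H flanked by two chelating OMOM groups should be removed in preference to those next to the weaker OMe director, followed by SN2 methylation of the aryllithium.

Step 3
Reactants: 6 5-methoxy-1,3-bis(methoxymethoxy)-2-methylbenzene; 7 methyl chloroformate
Product: 9 methyl 6-methoxy-2,4-bis(methoxymethoxy)-3-methylbenzoate, via aryllithium 8 (not isolated)
Conditions: n-BuLi (1.2 equiv), TMEDA, THF, −20 to 0 °C; then added to ClCO2Me (3 equiv), THF, −78 °C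
Reagents that add atoms: methyl chloroformate 7, COC(=O)Cl
Why: Second directed ortho-metalation at one of the two equivalent remaining ring positions (between OMOM and OMe) and acylation by the chloroformate, with inverse addition and the flanking groups preventing a second addition to the hindered ester.

Step 4
Reactants: 9 methyl 6-methoxy-2,4-bis(methoxymethoxy)-3-methylbenzoate; 10 N-iodosuccinimide
Product: 11 methyl 3-iodo-2-methoxy-4,6-bis(methoxymethoxy)-5-methylbenzoate
Conditions: NIS (1.1 equiv), DMF, rt, dark
Reagents that add atoms: N-iodosuccinimide 10, O=C1CCC(=O)N1I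
Why: Electrophilic aromatic iodination at the only free ring position, activated by two ortho and one para oxygen substituents, under neutral conditions that leave the MOM acetals intact.

Step 5
Reactants: 11 methyl 3-iodo-2-methoxy-4,6-bis(methoxymethoxy)-5-methylbenzoate; 12 3-phenylcyclobutanone
Product: 15 methyl 3-(cis-1-hydroxy-3-phenylcyclobutyl)-2-methoxy-4,6-bis(methoxymethoxy)-5-methylbenzoate (hydroxyl cis to phenyl, achiral), via arylmagnesium chloride 13 (not isolated), via magnesium alkoxide 14 (not isolated)
Conditions: i-PrMgCl·LiCl (1.1 equiv), THF, −20 °C; then LaCl3·2LiCl (1 equiv), 12, −20 to 0 °C; sat. aq. NH4Cl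
Reagents that add atoms: none
Why: Iodine–magnesium exchange (the flanked ester survives at low temperature) and 1,2-addition of the aryl Grignard reagent to the ketone with LaCl3·2LiCl suppressing enolization; attack anti to phenyl should place OH cis to phenyl, and the product keeps the mirror plane needed in step 9.

Step 6
Reactants: 16 prop-2-yn-1-ol; 17 5-bromo-2-methylpent-2-ene
Product: 20 7-methyloct-6-en-2-yn-1-ol, via dilithium alkynide alkoxide 18 (not isolated), via lithium alkoxide 19 (not isolated)
Conditions: n-BuLi (2.1 equiv), THF–DMPU, −78 to 0 °C; then 17, 0 °C to rt; sat. aq. NH4Cl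
Reagents that add atoms: none
Why: Alkylation of the propargyl alcohol dianion, which reacts at the acetylide carbon in an SN2 displacement of the primary bromide.

Step 7
Reactants: 20 7-methyloct-6-en-2-yn-1-ol
Product: 21 7-methyloct-6-en-2-ynal
Conditions: MnO2 (excess), CH2Cl2, rt
Reagents that add atoms: none
Why: Selective MnO2 oxidation of the propargylic alcohol to the ynal without touching the isolated trisubstituted alkene.

Step 8
Reactants: 21 7-methyloct-6-en-2-ynal; 22 sodium iodide
Product: 23 (2Z)-3-iodo-7-methylocta-2,6-dienal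
Conditions: NaI (1.5 equiv), AcOH, 0 °C to rt, dark
Reagents that add atoms: sodium iodide 22, [Na+].[I-]
Why: Conjugate hydroiodination of the ynal, in which iodide adds to the β-carbon and the allenolate is protonated anti, so that the (Z)-β-iodo enal (iodine and formyl cis) should form under kinetic control.

Step 9
Reactants: 15 methyl 3-(cis-1-hydroxy-3-phenylcyclobutyl)-2-methoxy-4,6-bis(methoxymethoxy)-5-methylbenzoate; 23 (2Z)-3-iodo-7-methylocta-2,6-dienal
Product: 26 methyl 2-methoxy-4,6-bis(methoxymethoxy)-5-methyl-3-{[(6S)-4-(4-methylpent-3-en-1-yl)-6-phenylcyclohexa-1,3-dien-1-yl]carbonyl}benzoate (6S here is the same spatial arrangement as 6R in 28; only the rank of C1 changes), via keto enal 24 (not isolated), via aldol adduct 25 (not isolated)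
Conditions: Pd(OAc)2 (5 mol %), t-Bu-PHOX (10 mol %; the antipode that gives (6S)-26), Cs2CO3 (2.2 equiv), toluene, 50 °C; then 90 °C in the same flask
Reagents that add atoms: none
Why: Proposed new method: zerovalent palladium (from Pd(OAc)2 and the phosphine) inserts into the C–I bond of 23, the caesium alkoxide of 15 replaces iodide, and strain-driven β-carbon elimination cleaves one of the two enantiotopic ring bonds at the carbinol carbon to give an aryl ketone bearing a primary alkylpalladium, which reductively eliminates with the alkenyl group with retention of the (Z) geometry and so forms C4–C5 (24). The closest known reaction types are the palladium-catalysed enantioselective ring-opening arylation and alkenylation of tert-cyclobutanols with aryl and alkenyl halides and the base-mediated intramolecular aldol condensation of keto aldehydes; new is their merger into a formal [3+3] annulation and the use of a β-iodo enal as the alkenyl partner. Ring closure is a 6-(enolexo)-exo-trig aldol addition of the caesium enolate of the ketone (C1 is its only enolizable carbon and the enal has no α-hydrogen) to the cis-disposed formyl group (25), followed by E1cB dehydration to the conjugated dienone 26, which forms C1–C2. The only stereocentre formed, C6, is controlled by the chiral P,N ligand, which decides which of the two enantiotopic C–C bonds migrates to palladium; C6 is not acidic and is not touched later. The step needs oxidative addition and alkoxide exchange to outrun attack of base on the iodo enal (secured by the reactive electron-poor C–I bond and the poorly nucleophilic tertiary alkoxide), C–C reductive elimination to outrun β-hydride elimination (secured by the chelating ligand, as in the known arylations), and closure at C1–C2 only (secured by the (Z) geometry, since closure of C1 onto C4 would give a four-membered ring).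

Step 10
Reactants: 26 methyl 2-methoxy-4,6-bis(methoxymethoxy)-5-methyl-3-{[(6S)-4-(4-methylpent-3-en-1-yl)-6-phenylcyclohexa-1,3-dien-1-yl]carbonyl}benzoate
Product: 28 methyl 2-methoxy-4,6-bis(methoxymethoxy)-5-methyl-3-{[(1R,6R)-4-(4-methylpent-3-en-1-yl)-6-phenylcyclohex-3-en-1-yl]carbonyl}benzoate, via cis epimer 27 (not isolated)
Conditions: Cu(OAc)2·H2O (5 mol %), 1,2-bis(diphenylphosphino)benzene (5 mol %), (EtO)2MeSiH (2 equiv), t-BuOH (2 equiv), toluene, rt; then DBU (0.5 equiv), 40 °C
Reagents that add atoms: none
Why: Ligated copper hydride 1,4-reduction of the dienone, in which hydride should go to the unsubstituted β-carbon C2 and not to the fully substituted δ-carbon C4, the enolate is protonated by t-BuOH, and DBU-mediated enolization equilibrates C1 to the more stable trans-diequatorial (1R,6R) ketone relative to the fixed C6 centre.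

Step 11
Reactants: 28 methyl 2-methoxy-4,6-bis(methoxymethoxy)-5-methyl-3-{[(1R,6R)-4-(4-methylpent-3-en-1-yl)-6-phenylcyclohex-3-en-1-yl]carbonyl}benzoate
Product: 29 methyl 2,4-dihydroxy-6-methoxy-3-methyl-5-{[(1R,6R)-4-(4-methylpent-3-en-1-yl)-6-phenylcyclohex-3-en-1-yl]carbonyl}benzoate (target)
Conditions: ZnBr2 (2.2 equiv), n-PrSH (4.4 equiv), CH2Cl2, 0 °C to rt, short reaction time
Reagents that add atoms: none
Why: Lewis acid-assisted thiolytic cleavage of both aryl MOM acetals (helped by chelation to the ortho carbonyl groups) under aprotic, brief conditions that should spare the trisubstituted alkenes, the ester and the epimerizable C1 centre.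

**Compound list**

1 | 5-methoxyresorcinol (5-methoxybenzene-1,3-diol) | COc1cc(O)cc(O)c1 | starting material
2 | chloromethyl methyl ether | COCCl | starting material
3 | 1-methoxy-3,5-bis(methoxymethoxy)benzene | COCOc1cc(OC)cc(OCOC)c1 | intermediate
4 | iodomethane | CI | starting material
5 | [4-methoxy-2,6-bis(methoxymethoxy)phenyl]lithium | [Li]c1c(OCOC)cc(OC)cc1OCOC | intermediate (not isolated)
6 | 5-methoxy-1,3-bis(methoxymethoxy)-2-methylbenzene | Cc1c(OCOC)cc(OC)cc1OCOC | intermediate
7 | methyl chloroformate | COC(=O)Cl | starting material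
8 | [6-methoxy-2,4-bis(methoxymethoxy)-3-methylphenyl]lithium | [Li]c1c(OCOC)c(C)c(OCOC)cc1OC | intermediate (not isolated)
9 | methyl 6-methoxy-2,4-bis(methoxymethoxy)-3-methylbenzoate | COC(=O)c1c(OCOC)c(C)c(OCOC)cc1OC | intermediate
10 | N-iodosuccinimide | O=C1CCC(=O)N1I | starting material
11 | methyl 3-iodo-2-methoxy-4,6-bis(methoxymethoxy)-5-methylbenzoate | COC(=O)c1c(OCOC)c(C)c(OCOC)c(I)c1OC | intermediate
12 | 3-phenylcyclobutanone | O=C1CC(c2ccccc2)C1 | starting material
13 | chloro[2-methoxy-3-(methoxycarbonyl)-4,6-bis(methoxymethoxy)-5-methylphenyl]magnesium | COC(=O)c1c(OCOC)c(C)c(OCOC)c([Mg]Cl)c1OC | intermediate (not isolated)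
14 | chloromagnesium alkoxide of 15 (O–MgCl cis to phenyl) | COC(=O)c1c(OCOC)c(C)c(OCOC)c([C@@]2(O[Mg]Cl)C[C@H](c3ccccc3)C2)c1OC | intermediate (not isolated)
15 | methyl 3-(cis-1-hydroxy-3-phenylcyclobutyl)-2-methoxy-4,6-bis(methoxymethoxy)-5-methylbenzoate (OH cis to phenyl) | COC(=O)c1c(OCOC)c(C)c(OCOC)c([C@@]2(O)C[C@H](c3ccccc3)C2)c1OC | intermediate
16 | prop-2-yn-1-ol | C#CCO | starting material
17 | 5-bromo-2-methylpent-2-ene | CC(C)=CCCBr | starting material
18 | dilithium salt of prop-2-yn-1-ol (C- and O-lithiated) | [Li]C#CCO[Li] | intermediate (not isolated)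
19 | lithium 7-methyloct-6-en-2-yn-1-olate | CC(C)=CCCC#CCO[Li] | intermediate (not isolated)
20 | 7-methyloct-6-en-2-yn-1-ol | CC(C)=CCCC#CCO | intermediate
21 | 7-methyloct-6-en-2-ynal | CC(C)=CCCC#CC=O | intermediate
22 | sodium iodide | [Na+].[I-] | starting material
23 | (2Z)-3-iodo-7-methylocta-2,6-dienal | O=C/C=C(\I)CCC=C(C)C | intermediate
24 | methyl 2-methoxy-4,6-bis(methoxymethoxy)-5-methyl-3-[(3R,5Z)-5-(4-methylpent-3-en-1-yl)-7-oxo-3-phenylhept-5-enoyl]benzoate | COC(=O)c1c(OCOC)c(C)c(OCOC)c(C(=O)C[C@H](c2ccccc2)C/C(CCC=C(C)C)=C\C=O)c1OC | intermediate (not isolated)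
25 | methyl 3-{[(6R)-2-hydroxy-4-(4-methylpent-3-en-1-yl)-6-phenylcyclohex-3-en-1-yl]carbonyl}-2-methoxy-4,6-bis(methoxymethoxy)-5-methylbenzoate (C1 and C2 as a mixture) | COC(=O)c1c(OCOC)c(C)c(OCOC)c(C(=O)C2C(O)C=C(CCC=C(C)C)C[C@H]2c2ccccc2)c1OC | intermediate (not isolated)
26 | methyl 2-methoxy-4,6-bis(methoxymethoxy)-5-methyl-3-{[(6S)-4-(4-methylpent-3-en-1-yl)-6-phenylcyclohexa-1,3-dien-1-yl]carbonyl}benzoate | COC(=O)c1c(OCOC)c(C)c(OCOC)c(C(=O)C2=CC=C(CCC=C(C)C)C[C@H]2c2ccccc2)c1OC | intermediate
27 | methyl 2-methoxy-4,6-bis(methoxymethoxy)-5-methyl-3-{[(1S,6R)-4-(4-methylpent-3-en-1-yl)-6-phenylcyclohex-3-en-1-yl]carbonyl}benzoate (cis) | COC(=O)c1c(OCOC)c(C)c(OCOC)c(C(=O)[C@H]2CC=C(CCC=C(C)C)C[C@H]2c2ccccc2)c1OC | intermediate (not isolated)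
28 | methyl 2-methoxy-4,6-bis(methoxymethoxy)-5-methyl-3-{[(1R,6R)-4-(4-methylpent-3-en-1-yl)-6-phenylcyclohex-3-en-1-yl]carbonyl}benzoate (trans) | COC(=O)c1c(OCOC)c(C)c(OCOC)c(C(=O)[C@@H]2CC=C(CCC=C(C)C)C[C@H]2c2ccccc2)c1OC | intermediate
29 | methyl 2,4-dihydroxy-6-methoxy-3-methyl-5-{[(1R,6R)-4-(4-methylpent-3-en-1-yl)-6-phenylcyclohex-3-en-1-yl]carbonyl}benzoate | COC(=O)c1c(O)c(C)c(O)c(C(=O)[C@@H]2CC=C(CCC=C(C)C)C[C@H]2c2ccccc2)c1OC | target

**Step count and risks**

Total step count: 11. Longest linear sequence: 8 steps (steps 1–5, 9, 10, 11); steps 6–8 form the convergent side branch.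

Steps most likely to fail:

1. Step 9 (proposed new method). What may go wrong: consumption of the iodo enal by base (alkoxide addition–elimination, self-condensation) before oxidative addition, β-hydride elimination of the alkylpalladium intermediate, or loss of enantiocontrol through coordination of the free aldehyde. The fallback uses known chemistry only, sets out from 15 and 23 and comes back at 26. The aldehyde of 23 is masked (HC(OMe)3, PPTS, MeOH) as (2Z)-3-iodo-1,1-dimethoxy-7-methylocta-2,6-diene F1. The established palladium-catalysed enantioselective ring-opening alkenylation of 15 with F1 (catalyst and base of step 9, 50 °C) should give methyl 3-[(3R,5Z)-7,7-dimethoxy-5-(4-methylpent-3-en-1-yl)-3-phenylhept-5-enoyl]-2-methoxy-4,6-bis(methoxymethoxy)-5-methylbenzoate F2. Mild hydrolysis (PPTS, acetone–water) then frees keto enal 24, now isolated, and a separate aldol condensation (piperidinium acetate, toluene, 60 °C) closes it to 26.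

2. Step 10. What may go wrong: hydride delivery to C4 (1,6-reduction) or to the ketone, giving alkene-position isomers, or incomplete equilibration at C1. The fallback sets out from 20 and 15 and comes back at 28; it forms C1–C2 by enolate alkylation at the alcohol oxidation level, so no reduction is needed. trans-Hydroalumination–iodination of 20 (NaAlH2(OCH2CH2OMe)2, THF, 0 °C; then I2, −78 °C) should give (2Z)-3-iodo-7-methylocta-2,6-dien-1-ol F3, which is silylated (TBSCl, imidazole) to tert-butyl{[(2Z)-3-iodo-7-methylocta-2,6-dien-1-yl]oxy}dimethylsilane F4. Ring-opening alkenylation of 15 with F4 under the catalyst of step 9 should give methyl 3-[(3R,5Z)-7-{[tert-butyl(dimethyl)silyl]oxy}-5-(4-methylpent-3-en-1-yl)-3-phenylhept-5-enoyl]-2-methoxy-4,6-bis(methoxymethoxy)-5-methylbenzoate F5. n-Bu4NF frees methyl 3-[(3R,5Z)-7-hydroxy-5-(4-methylpent-3-en-1-yl)-3-phenylhept-5-enoyl]-2-methoxy-4,6-bis(methoxymethoxy)-5-methylbenzoate F6, and CBr4/PPh3 converts it into methyl 3-[(3R,5Z)-7-bromo-5-(4-methylpent-3-en-1-yl)-3-phenylhept-5-enoyl]-2-methoxy-4,6-bis(methoxymethoxy)-5-methylbenzoate F7. LiN(SiMe3)2 (THF, −78 to 0 °C) then closes the ring by intramolecular SN2 alkylation of the ketone enolate, and DBU equilibration gives 28.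

3. Step 5. What may go wrong: incomplete iodine–magnesium exchange on the hindered, electron-rich iodide, attack of the organomagnesium on the ester, or enolization of 12 outpacing carbonyl addition. The fallback sets out from 6 (through aryllithium 8) and 12 and comes back at 15; it makes the aryl–ring bond before the ester is present, so that a more nucleophilic ester-free aryllithium can be used. Aryllithium 8 (with anhydrous CeCl3, THF, −78 °C) is added to 12 to give cis-1-[6-methoxy-2,4-bis(methoxymethoxy)-3-methylphenyl]-3-phenylcyclobutan-1-ol F8. Double deprotonation (n-BuLi, 2.3 equiv, TMEDA; alkoxide plus the last ring C–H) and quenching with excess ClCO2Me give the ester carbonate methyl 2-methoxy-3-{cis-1-[(methoxycarbonyl)oxy]-3-phenylcyclobutyl}-4,6-bis(methoxymethoxy)-5-methylbenzoate F9. Selective methanolysis of the carbonate (K2CO3, MeOH, 0 °C; the flanked aryl ester is inert) returns 15.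

**Further compounds**

F1 | step 9 | (2Z)-3-iodo-1,1-dimethoxy-7-methylocta-2,6-diene | COC(OC)/C=C(\I)CCC=C(C)C
F2 | step 9 | methyl 3-[(3R,5Z)-7,7-dimethoxy-5-(4-methylpent-3-en-1-yl)-3-phenylhept-5-enoyl]-2-methoxy-4,6-bis(methoxymethoxy)-5-methylbenzoate | COC(=O)c1c(OCOC)c(C)c(OCOC)c(C(=O)C[C@H](c2ccccc2)C/C(CCC=C(C)C)=C\C(OC)OC)c1OC
F3 | step 10 | (2Z)-3-iodo-7-methylocta-2,6-dien-1-ol | OC/C=C(\I)CCC=C(C)C
F4 | step 10 | tert-butyl{[(2Z)-3-iodo-7-methylocta-2,6-dien-1-yl]oxy}dimethylsilane | CC(C)(C)[Si](C)(C)OC/C=C(\I)CCC=C(C)C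
F5 | step 10 | methyl 3-[(3R,5Z)-7-{[tert-butyl(dimethyl)silyl]oxy}-5-(4-methylpent-3-en-1-yl)-3-phenylhept-5-enoyl]-2-methoxy-4,6-bis(methoxymethoxy)-5-methylbenzoate | COC(=O)c1c(OCOC)c(C)c(OCOC)c(C(=O)C[C@H](c2ccccc2)C/C(CCC=C(C)C)=C\CO[Si](C)(C)C(C)(C)C)c1OC
F6 | step 10 | methyl 3-[(3R,5Z)-7-hydroxy-5-(4-methylpent-3-en-1-yl)-3-phenylhept-5-enoyl]-2-methoxy-4,6-bis(methoxymethoxy)-5-methylbenzoate | COC(=O)c1c(OCOC)c(C)c(OCOC)c(C(=O)C[C@H](c2ccccc2)C/C(CCC=C(C)C)=C\CO)c1OC
F7 | step 10 | methyl 3-[(3R,5Z)-7-bromo-5-(4-methylpent-3-en-1-yl)-3-phenylhept-5-enoyl]-2-methoxy-4,6-bis(methoxymethoxy)-5-methylbenzoate | COC(=O)c1c(OCOC)c(C)c(OCOC)c(C(=O)C[C@H](c2ccccc2)C/C(CCC=C(C)C)=C\CBr)c1OC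
F8 | step 5 | cis-1-[6-methoxy-2,4-bis(methoxymethoxy)-3-methylphenyl]-3-phenylcyclobutan-1-ol (OH cis to phenyl) | COc1cc(OCOC)c(C)c(OCOC)c1[C@@]1(O)C[C@H](c2ccccc2)C1
F9 | step 5 | methyl 2-methoxy-3-{cis-1-[(methoxycarbonyl)oxy]-3-phenylcyclobutyl}-4,6-bis(methoxymethoxy)-5-methylbenzoate | COC(=O)c1c(OCOC)c(C)c(OCOC)c([C@@]2(OC(=O)OC)C[C@H](c3ccccc3)C2)c1OC
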